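**Plan**

1. The pyran ring is cut at C3–C4 and at O1–C2, with C2 raised to the lactol level. Ring A becomes an ortho-quinone methide and ring B a 2-arylacetaldehyde; the three phenols carry silyl ethers.
2. The enabling feature: on ring A, O1 sits ortho to the C4 methylene, so the 2-hydroxybenzyl unit is a latent oxadiene O1=C8a–C4a=C4, stabilised by the para oxygen on C7. C3 is alpha to C2, which can be an aldehyde carbon and hence an enamine.
3. Both aryl halves carry the same 2,4-dioxygenated 5-(1,1-dimethylallyl)phenyl pattern, so both come from one aldehyde 6, made from 1 by O-prenylation, silylation and aromatic Claisen rearrangement.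
4. Forward: 1 → 6 (steps 1–4); 6 → aldehyde 8 (steps 5, 6) and 6 → sulfone 11 (steps 7, 8); a formal [4+2] annulation closes the pyran ring (step 9); the C2 hydroxyl is reduced off (step 10); desilylation (step 11).
5. Stereochemistry: the single stereocentre C3 (R) is set in step 9 by the (R)-diphenylprolinol silyl ether catalyst, through face-selective attack of its enamine on the methide carbon.

Key step: step 9

Remark: isoflavan numbering is used (O1, C2, C3, C4, C4a–C8a for ring A, primed locants for ring B). Lactol 13 is carried on as a mixture of C2 epimers, which is of no consequence because C2 becomes CH2.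

**Step 1**
Reactants: 1 2,4-dihydroxybenzaldehyde; 2 prenyl bromide (1-bromo-3-methylbut-2-ene)
Product: 3 2-hydroxy-4-[(3-methylbut-2-en-1-yl)oxy]benzaldehyde
Conditions: K2CO3 (1.0 equiv), acetone, rt
Reagents that add atoms: none
Why: Williamson ether synthesis; the 4-hydroxyl is the more acidic one and, unlike the 2-hydroxyl, is not held in a hydrogen bond to the formyl oxygen, so one equivalent of base and bromide should alkylate O4 only.

**Step 2**
Reactants: 3 2-hydroxy-4-[(3-methylbut-2-en-1-yl)oxy]benzaldehyde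
Product: 4 2-[(tert-butyldimethylsilyl)oxy]-4-[(3-methylbut-2-en-1-yl)oxy]benzaldehyde
Conditions: t-BuMe2SiCl, imidazole, DMF, rt
Reagents that add atoms: tert-butyldimethylsilyl chloride, CC(C)(C)[Si](C)(C)Cl
Why: Silyl ether formation on a phenol; capping O2 removes the O–H···O=C chelate that would steer the coming rearrangement to C3, and the group later protects the 2'-oxygen of ring B.

**Step 3**
Reactants: 4 2-[(tert-butyldimethylsilyl)oxy]-4-[(3-methylbut-2-en-1-yl)oxy]benzaldehyde
Product: 5 2-[(tert-butyldimethylsilyl)oxy]-4-hydroxy-5-(2-methylbut-3-en-2-yl)benzaldehyde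
Conditions: 1,2-dichlorobenzene, 180 °C, sealed tube
Reagents that add atoms: none
Why: Aromatic Claisen rearrangement ([3,3]-sigmatropic shift, then tautomerisation of the dienone), in which the tertiary terminus of the prenyl group bonds to the ring and so gives the 1,1-dimethylallyl group ortho to the freed hydroxyl; C5 should be preferred over C3 because C3 lies between two oxygen substituents (one a bulky silyloxy group) and C5 is para to that donor.

**Step 4**
Reactants: 5 2-[(tert-butyldimethylsilyl)oxy]-4-hydroxy-5-(2-methylbut-3-en-2-yl)benzaldehyde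
Product: 6 2-[(tert-butyldimethylsilyl)oxy]-5-(2-methylbut-3-en-2-yl)-4-[(triisopropylsilyl)oxy]benzaldehyde
Conditions: i-Pr3SiOSO2CF3, 2,6-lutidine, CH2Cl2, 0 °C to rt
Reagents that add atoms: triisopropylsilyl trifluoromethanesulfonate, CC(C)[Si](OS(=O)(=O)C(F)(F)F)(C(C)C)C(C)C
Why: Silyl ether formation with the reactive silyl triflate, needed because the hydroxyl is flanked by the quaternary carbon; the bulky i-Pr3Si group is chosen so that it should survive the later base-mediated removal of the t-BuMe2Si group.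

**Step 5**
Reactants: 6 2-[(tert-butyldimethylsilyl)oxy]-5-(2-methylbut-3-en-2-yl)-4-[(triisopropylsilyl)oxy]benzaldehyde
Product: 7 tert-butyl{2-(2-methoxyethenyl)-4-(2-methylbut-3-en-2-yl)-5-[(triisopropylsilyl)oxy]phenoxy}dimethylsilane (E/Z mixture)
Conditions: Ph3P(CH2OMe)Cl, NaN(SiMe3)2, THF, −78 to 0 °C
Reagents that add atoms: (methoxymethyl)triphenylphosphonium chloride, COC[P+](c1ccccc1)(c1ccccc1)c1ccccc1.[Cl-]
Why: Wittig olefination with the non-stabilised methoxymethylene ylide, a one-carbon homologation that brings in the carbon that becomes C2; aryl silyl ethers and the terminal alkene are inert to the ylide.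

**Step 6**
Reactants: 7 tert-butyl{2-(2-methoxyethenyl)-4-(2-methylbut-3-en-2-yl)-5-[(triisopropylsilyl)oxy]phenoxy}dimethylsilane
Product: 8 2-{2-[(tert-butyldimethylsilyl)oxy]-5-(2-methylbut-3-en-2-yl)-4-[(triisopropylsilyl)oxy]phenyl}acetaldehyde
Conditions: 2 M aq. HCl, THF, rt
Reagents that add atoms: water, O
Why: Acid-catalysed enol ether hydrolysis (protonation at the aryl-bearing carbon, hydration of the oxocarbenium ion, loss of methanol); aryl silyl ethers and the monosubstituted alkene should tolerate dilute acid at room temperature, and the aldehyde is used without storage.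

**Step 7**
Reactants: 6 2-[(tert-butyldimethylsilyl)oxy]-5-(2-methylbut-3-en-2-yl)-4-[(triisopropylsilyl)oxy]benzaldehyde
Product: 10 2-(hydroxymethyl)-4-(2-methylbut-3-en-2-yl)-5-[(triisopropylsilyl)oxy]phenol, via phenol aldehyde 9 (not isolated)
Conditions: K2CO3, MeOH, 0 °C; then NaBH4, 0 °C; NH4Cl work-up
Reagents that add atoms: none
Why: Base-mediated methanolysis of the aryl silyl ether activated by the ortho formyl group (the hindered i-Pr3Si ether should stay), then carbonyl reduction by NaBH4; removing the silyl group first prevents its migration to the benzylic alkoxide.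

**Step 8**
Reactants: 10 2-(hydroxymethyl)-4-(2-methylbut-3-en-2-yl)-5-[(triisopropylsilyl)oxy]phenol
Product: 11 4-(2-methylbut-3-en-2-yl)-2-[(4-methylbenzenesulfonyl)methyl]-5-[(triisopropylsilyl)oxy]phenol
Conditions: p-TolSO2H, CH2Cl2, rt
Reagents that add atoms: 4-methylbenzenesulfinic acid, Cc1ccc(cc1)S(=O)O
Why: Acid-promoted SN1-type substitution of the electron-rich benzylic alcohol (cation stabilised by the ortho hydroxyl and the para silyloxy group) by the sulfur of the sulfinic acid, giving a bench-stable sulfone as the ortho-quinone methide precursor.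

**Step 9**
Reactants: 8 2-{2-[(tert-butyldimethylsilyl)oxy]-5-(2-methylbut-3-en-2-yl)-4-[(triisopropylsilyl)oxy]phenyl}acetaldehyde; 11 4-(2-methylbut-3-en-2-yl)-2-[(4-methylbenzenesulfonyl)methyl]-5-[(triisopropylsilyl)oxy]phenol
Product: 13 (3R)-3-{2-[(tert-butyldimethylsilyl)oxy]-5-(2-methylbut-3-en-2-yl)-4-[(triisopropylsilyl)oxy]phenyl}-6-(2-methylbut-3-en-2-yl)-7-[(triisopropylsilyl)oxy]-3,4-dihydro-2H-chromen-2-ol (lactol; both C2 epimers), via ortho-quinone methide 12 (not isolated)
Conditions: (R)-2-[diphenyl(trimethylsilyloxy)methyl]pyrrolidine (20 mol %), Na2CO3 (1.5 equiv), CH2Cl2/H2O, 0 °C, slow addition of 11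
Reagents that add atoms: none
Why: Na2CO3 deprotonates the phenol of 11 and loss of sulfinate gives the ortho-quinone methide 12 (oxadiene O1=C8a–C4a=C4), while aldehyde 8 condenses reversibly with the secondary amine to its E-enamine; the enamine carbon (C3) adds to the methide carbon (C4), the phenoxide oxygen closes onto the iminium carbon (C2), and hydrolysis releases lactol 13 and the amine. The closest known reaction type is the diarylprolinol silyl ether catalysed formal [4+2] annulation (inverse-electron-demand oxa-Diels-Alder type, Michael addition then hemiaminal formation) of enolisable aldehydes with ortho-quinone methides released from 2-(sulfonylalkyl)phenols, which gives chroman-2-ols. The pyran ring closes as a formal [4+2] cycloaddition in which the C3–C4 bond forms first and the O1–C2 bond follows by 6-exo-trig attack of the phenoxide on the iminium ion. C3 is the only stereocentre that matters: the CPh2(OSiMe3) group of the (R)-catalyst shields the Si face of the enamine carbon, so the methide should add to the Re face and give (3R), while the anomeric centre C2 forms as a mixture and is removed in step 10. The step needs facial selectivity (secured by the catalyst), a single methide (secured by the silyl ether on O7, which leaves only O1 free and whose para donation stabilises the methide), C–C bond formation at C3 rather than at oxygen (fixed by the polarity of enamine and methide), and retention of the labile alpha-aryl configuration, which the immediate lactol closure by O1 should protect from amine-mediated enolisation.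

**Step 10**
Reactants: 13 (3R)-lactol
Product: 14 (3R)-3-{2-[(tert-butyldimethylsilyl)oxy]-5-(2-methylbut-3-en-2-yl)-4-[(triisopropylsilyl)oxy]phenyl}-6-(2-methylbut-3-en-2-yl)-7-[(triisopropylsilyl)oxy]-3,4-dihydro-2H-chromene
Conditions: Et3SiH (5 equiv), BF3·OEt2, CH2Cl2, −78 to −40 °C
Reagents that add atoms: none
Why: Ionic hydrogenation of a lactol (Lewis acid ionisation to the cyclic oxocarbenium ion, then hydride transfer from the silane), a standard conversion of chroman-2-ols into chromans; low temperature and excess silane are meant to outrun loss of H3 from the cation so that C3 keeps its configuration, and aryl silyl ethers and terminal alkenes should not react.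

**Step 11**
Reactants: 14 (3R)-tris-silyl isoflavan
Product: 15 Manuifolin E, (3R)-3-[2,4-dihydroxy-5-(2-methylbut-3-en-2-yl)phenyl]-6-(2-methylbut-3-en-2-yl)-3,4-dihydro-2H-chromen-7-ol
Conditions: Bu4NF (3.3 equiv), AcOH (3.3 equiv), THF, 0 °C to rt
Reagents that add atoms: none
Why: Fluoride-mediated cleavage of the three aryl silyl ethers (desilylation), buffered with acetic acid so that the phenoxides are protonated at once; the non-acidic conditions spare the ortho-(1,1-dimethylallyl)phenol units, which cyclise to dihydrobenzofurans under strong acid, and C3 is not touched.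

**Compound list**

1 | 2,4-dihydroxybenzaldehyde | O=Cc1ccc(O)cc1O | starting material
2 | prenyl bromide (1-bromo-3-methylbut-2-ene) | CC(C)=CCBr | starting material
3 | 2-hydroxy-4-[(3-methylbut-2-en-1-yl)oxy]benzaldehyde | O=Cc1ccc(OCC=C(C)C)cc1O | intermediate
4 | 2-[(tert-butyldimethylsilyl)oxy]-4-[(3-methylbut-2-en-1-yl)oxy]benzaldehyde | O=Cc1ccc(OCC=C(C)C)cc1O[Si](C)(C)C(C)(C)C | intermediate
5 | 2-[(tert-butyldimethylsilyl)oxy]-4-hydroxy-5-(2-methylbut-3-en-2-yl)benzaldehyde | O=Cc1cc(C(C)(C)C=C)c(O)cc1O[Si](C)(C)C(C)(C)C | intermediate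
6 | 2-[(tert-butyldimethylsilyl)oxy]-5-(2-methylbut-3-en-2-yl)-4-[(triisopropylsilyl)oxy]benzaldehyde | O=Cc1cc(C(C)(C)C=C)c(O[Si](C(C)C)(C(C)C)C(C)C)cc1O[Si](C)(C)C(C)(C)C | intermediate
7 | tert-butyl{2-(2-methoxyethenyl)-4-(2-methylbut-3-en-2-yl)-5-[(triisopropylsilyl)oxy]phenoxy}dimethylsilane (E/Z mixture) | COC=Cc1cc(C(C)(C)C=C)c(O[Si](C(C)C)(C(C)C)C(C)C)cc1O[Si](C)(C)C(C)(C)C | intermediate
8 | 2-{2-[(tert-butyldimethylsilyl)oxy]-5-(2-methylbut-3-en-2-yl)-4-[(triisopropylsilyl)oxy]phenyl}acetaldehyde | O=CCc1cc(C(C)(C)C=C)c(O[Si](C(C)C)(C(C)C)C(C)C)cc1O[Si](C)(C)C(C)(C)C | intermediate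
9 | 2-hydroxy-5-(2-methylbut-3-en-2-yl)-4-[(triisopropylsilyl)oxy]benzaldehyde (not isolated) | O=Cc1cc(C(C)(C)C=C)c(O[Si](C(C)C)(C(C)C)C(C)C)cc1O | intermediate
10 | 2-(hydroxymethyl)-4-(2-methylbut-3-en-2-yl)-5-[(triisopropylsilyl)oxy]phenol | OCc1cc(C(C)(C)C=C)c(O[Si](C(C)C)(C(C)C)C(C)C)cc1O | intermediate
11 | 4-(2-methylbut-3-en-2-yl)-2-[(4-methylbenzenesulfonyl)methyl]-5-[(triisopropylsilyl)oxy]phenol | Cc1ccc(cc1)S(=O)(=O)Cc1cc(C(C)(C)C=C)c(O[Si](C(C)C)(C(C)C)C(C)C)cc1O | intermediate
12 | 6-methylidene-4-(2-methylbut-3-en-2-yl)-3-[(triisopropylsilyl)oxy]cyclohexa-2,4-dien-1-one (ortho-quinone methide, not isolated) | C=C1C=C(C(C)(C)C=C)C(O[Si](C(C)C)(C(C)C)C(C)C)=CC1=O | intermediate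
13 | (3R)-3-{2-[(tert-butyldimethylsilyl)oxy]-5-(2-methylbut-3-en-2-yl)-4-[(triisopropylsilyl)oxy]phenyl}-6-(2-methylbut-3-en-2-yl)-7-[(triisopropylsilyl)oxy]-3,4-dihydro-2H-chromen-2-ol (C2 epimers) | C=CC(C)(C)c1cc2c(cc1O[Si](C(C)C)(C(C)C)C(C)C)OC(O)[C@@H](c1cc(C(C)(C)C=C)c(O[Si](C(C)C)(C(C)C)C(C)C)cc1O[Si](C)(C)C(C)(C)C)C2 | intermediate
14 | (3R)-3-{2-[(tert-butyldimethylsilyl)oxy]-5-(2-methylbut-3-en-2-yl)-4-[(triisopropylsilyl)oxy]phenyl}-6-(2-methylbut-3-en-2-yl)-7-[(triisopropylsilyl)oxy]-3,4-dihydro-2H-chromene | C=CC(C)(C)c1cc2c(cc1O[Si](C(C)C)(C(C)C)C(C)C)OC[C@@H](c1cc(C(C)(C)C=C)c(O[Si](C(C)C)(C(C)C)C(C)C)cc1O[Si](C)(C)C(C)(C)C)C2 | intermediate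
15 | Manuifolin E, (3R)-3-[2,4-dihydroxy-5-(2-methylbut-3-en-2-yl)phenyl]-6-(2-methylbut-3-en-2-yl)-3,4-dihydro-2H-chromen-7-ol | C=CC(C)(C)c1cc2c(cc1O)OC[C@@H](c1cc(C(C)(C)C=C)c(O)cc1O)C2 | target

**Step count and risks**

Total steps: 11. Longest linear sequence: 9 steps (steps 1–6, 9, 10, 11; the branch through steps 7 and 8 is equally long).

Steps most likely to fail:

1. Step 9. The processes at risk are poor facial selectivity in the enamine addition, erosion of the C3 configuration by amine-mediated enolisation of the alpha-aryl aldehyde before or after lactol closure, and oligomerisation of the methide. The fallback replaces catalyst control by auxiliary control (Evans alkylation) and closes the pyran ring by Mitsunobu etherification; it sets out from 8 and 10 and returns at 14.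
 - Pinnick oxidation of 8 (NaClO2, NaH2PO4, 2-methylbut-2-ene, t-BuOH/H2O) should give the arylacetic acid F1.
 - Activation with Me3CCOCl/Et3N in THF gives the mixed pivalic anhydride F2 (not isolated), which acylates the lithium salt of (R)-4-benzyl-1,3-oxazolidin-2-one (n-BuLi, THF, −78 °C) to the imide F3.
 - Separately, 10 is O-allylated at the phenol (allyl bromide, K2CO3, acetone) to the allyl ether F4 and converted (CBr4, PPh3, CH2Cl2, 0 °C) into the benzyl bromide F5.
 - The sodium enolate of F3 (NaN(SiMe3)2, THF, −78 °C) is alkylated by F5 on the face away from the benzyl group to give the alkylated imide F6, with (R) configuration at the new centre.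
 - LiBH4 (THF/H2O, 0 °C) removes the auxiliary to give the primary alcohol F7.
 - Pd(PPh3)4 with morpholine (THF, rt) removes the allyl group to give the phenol alcohol F8.
 - PPh3 and diisopropyl azodicarboxylate (THF, 0 °C) close the O1–C2 bond to give 14.

2. Step 10. The process at risk is loss of H3 from the oxocarbenium ion to give the 3-aryl-4H-chromene enol ether and its reprotonation, which would racemise C3; partial loss of silyl ethers under the Lewis acid is a lesser risk. The fallback avoids the cation altogether; it sets out from 13 and returns at 14. NaBH4 (MeOH/THF, 0 °C) reduces the open-chain aldehyde form of 13 to the ring-opened diol F9 (the same structure as F8), and Mitsunobu etherification (PPh3, diisopropyl azodicarboxylate, THF, 0 °C) between the O1 phenol and the primary alcohol closes the ring again to 14.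

3. Step 3. The processes at risk are thermal migration or loss of the labile ortho-formyl silyl ether (which would restore the chelate and steer the shift to C3), further rearrangement of the product phenol (abnormal Claisen), and loss of isoprene from the ether. The fallback uses an acetal directing group and a water-accelerated rearrangement at lower temperature; it sets out from 3 and returns at 9, then 6.
 - MeOCH2Cl with i-Pr2NEt (CH2Cl2) gives the methoxymethyl ether F10.
 - Heating in EtOH/H2O (4:1, 130 °C, sealed tube) should give the rearranged phenol F11.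
 - i-Pr3SiOSO2CF3 with 2,6-lutidine gives the silyl ether F12.
 - Mild acid (1 M HCl in MeOH/THF, rt) cleaves the acetal ortho to the formyl group selectively and gives 9.
 - Silylation of 9 (t-BuMe2SiCl, imidazole, DMF) gives 6.

**Further compounds**

F1 | step 9 | 2-{2-[(tert-butyldimethylsilyl)oxy]-5-(2-methylbut-3-en-2-yl)-4-[(triisopropylsilyl)oxy]phenyl}acetic acid | OC(=O)Cc1cc(C(C)(C)C=C)c(O[Si](C(C)C)(C(C)C)C(C)C)cc1O[Si](C)(C)C(C)(C)C
F2 | step 9 | mixed anhydride of F1 with 2,2-dimethylpropanoic acid (not isolated) | CC(C)(C)C(=O)OC(=O)Cc1cc(C(C)(C)C=C)c(O[Si](C(C)C)(C(C)C)C(C)C)cc1O[Si](C)(C)C(C)(C)C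
F3 | step 9 | (4R)-4-benzyl-3-(2-{2-[(tert-butyldimethylsilyl)oxy]-5-(2-methylbut-3-en-2-yl)-4-[(triisopropylsilyl)oxy]phenyl}acetyl)-1,3-oxazolidin-2-one | O=C(Cc1cc(C(C)(C)C=C)c(O[Si](C(C)C)(C(C)C)C(C)C)cc1O[Si](C)(C)C(C)(C)C)N1C(=O)OC[C@H]1Cc1ccccc1
F4 | step 9 | {5-(2-methylbut-3-en-2-yl)-2-(prop-2-en-1-yloxy)-4-[(triisopropylsilyl)oxy]phenyl}methanol | OCc1cc(C(C)(C)C=C)c(O[Si](C(C)C)(C(C)C)C(C)C)cc1OCC=C
F5 | step 9 | 1-(bromomethyl)-5-(2-methylbut-3-en-2-yl)-2-(prop-2-en-1-yloxy)-4-[(triisopropylsilyl)oxy]benzene | BrCc1cc(C(C)(C)C=C)c(O[Si](C(C)C)(C(C)C)C(C)C)cc1OCC=C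
F6 | step 9 | (4R)-4-benzyl-3-[(2R)-2-{2-[(tert-butyldimethylsilyl)oxy]-5-(2-methylbut-3-en-2-yl)-4-[(triisopropylsilyl)oxy]phenyl}-3-{5-(2-methylbut-3-en-2-yl)-2-(prop-2-en-1-yloxy)-4-[(triisopropylsilyl)oxy]phenyl}propanoyl]-1,3-oxazolidin-2-one | O=C([C@H](Cc1cc(C(C)(C)C=C)c(O[Si](C(C)C)(C(C)C)C(C)C)cc1OCC=C)c1cc(C(C)(C)C=C)c(O[Si](C(C)C)(C(C)C)C(C)C)cc1O[Si](C)(C)C(C)(C)C)N1C(=O)OC[C@H]1Cc1ccccc1
F7 | step 9 | (2R)-2-{2-[(tert-butyldimethylsilyl)oxy]-5-(2-methylbut-3-en-2-yl)-4-[(triisopropylsilyl)oxy]phenyl}-3-{5-(2-methylbut-3-en-2-yl)-2-(prop-2-en-1-yloxy)-4-[(triisopropylsilyl)oxy]phenyl}propan-1-ol | OC[C@H](Cc1cc(C(C)(C)C=C)c(O[Si](C(C)C)(C(C)C)C(C)C)cc1OCC=C)c1cc(C(C)(C)C=C)c(O[Si](C(C)C)(C(C)C)C(C)C)cc1O[Si](C)(C)C(C)(C)C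
F8 | step 9 | 2-[(2R)-2-{2-[(tert-butyldimethylsilyl)oxy]-5-(2-methylbut-3-en-2-yl)-4-[(triisopropylsilyl)oxy]phenyl}-3-hydroxypropyl]-4-(2-methylbut-3-en-2-yl)-5-[(triisopropylsilyl)oxy]phenol | OC[C@H](Cc1cc(C(C)(C)C=C)c(O[Si](C(C)C)(C(C)C)C(C)C)cc1O)c1cc(C(C)(C)C=C)c(O[Si](C(C)C)(C(C)C)C(C)C)cc1O[Si](C)(C)C(C)(C)C
F9 | step 10 | 2-[(2R)-2-{2-[(tert-butyldimethylsilyl)oxy]-5-(2-methylbut-3-en-2-yl)-4-[(triisopropylsilyl)oxy]phenyl}-3-hydroxypropyl]-4-(2-methylbut-3-en-2-yl)-5-[(triisopropylsilyl)oxy]phenol (same structure as F8) | OC[C@H](Cc1cc(C(C)(C)C=C)c(O[Si](C(C)C)(C(C)C)C(C)C)cc1O)c1cc(C(C)(C)C=C)c(O[Si](C(C)C)(C(C)C)C(C)C)cc1O[Si](C)(C)C(C)(C)C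
F10 | step 3 | 2-(methoxymethoxy)-4-[(3-methylbut-2-en-1-yl)oxy]benzaldehyde | COCOc1cc(OCC=C(C)C)ccc1C=O
F11 | step 3 | 4-hydroxy-2-(methoxymethoxy)-5-(2-methylbut-3-en-2-yl)benzaldehyde | COCOc1cc(O)c(C(C)(C)C=C)cc1C=O
F12 | step 3 | 2-(methoxymethoxy)-5-(2-methylbut-3-en-2-yl)-4-[(triisopropylsilyl)oxy]benzaldehyde | COCOc1cc(O[Si](C(C)C)(C(C)C)C(C)C)c(C(C)(C)C=C)cc1C=O
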